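## Retrosynthetic overview

Labdane numbering is used for orientation: C4 carries Me and CO2Me, C6 the OAc, C8 the exocyclic CH2, C9 the dienyl chain, C10 the angular Me.

1. Target ⇐ bicyclic C4-hydroxymethyl compound (CH2OH → CO2H, then O-methylation); the C6 acetate, the exocyclic alkene and the diene are already in place.
2. Both carbocycles form in one operation: a Cp2TiCl-triggered radical cascade of an acyclic (6R)-acetoxy epoxy-tetraene. Ring A closes first (C4–C5), ring B second (C10–C9), and C8=CH2 arises by β-hydride loss.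
3. The only stereocentre of the acyclic precursor (C6) relays C4, C5, C9 and C10; it comes from CBS reduction of a skipped enone, followed by acetylation.
4. Enone ⇐ C6–C7 bond by acylation of an α-lithio allylic sulfone (C7–C15 triene) with an epoxy enoate (C1–C6, C18–C20), then reductive desulfonylation.
5. Sulfone ⇐ isoprene + PhSO2Cl, then Negishi dienylation; enoate ⇐ syn-carbocupration of methyl but-2-ynoate, then epoxidation.

Assumption: the target is taken exactly as drawn, i.e. methyl (1S,4aS,5R,8R,8aS)-8-(acetyloxy)-1,4a-dimethyl-6-methylidene-5-[(2E)-3-methylpenta-2,4-dien-1-yl]decahydronaphthalene-1-carboxylate (trans-decalin; CO2Me, OAc and side chain all equatorial). The oxirane carbon of 5 and 13–16 is left racemic on purpose because it is destroyed in step 9.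

## Route

Step 1
Reactants: 1 5-bromo-2-methylpent-1-ene; 2 methyl but-2-ynoate
Product: 4 methyl (2E)-3,7-dimethylocta-2,7-dienoate, via Grignard reagent 3 (not isolated)
Conditions: Mg, THF; CuBr·SMe2 (1.05 equiv), −78 °C; then 2, −78 °C; 1 M HCl quench
Reagents that add atoms: none
Why: Grignard formation followed by copper-mediated syn-carbometalation of the ynoate (Normant-type carbocupration) and protonation with retention gives only the (2E) ester, because the alkyl group and copper add to the same face of the triple bond.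

Step 2
Reactants: 4 methyl (2E)-3,7-dimethylocta-2,7-dienoate
Product: 5 methyl (2E)-3-methyl-6-(2-methyloxiran-2-yl)hex-2-enoate
Conditions: mCPBA, NaHCO3, CH2Cl2, 0 °C
Reagents that add atoms: mCPBA (3-chloroperoxybenzoic acid), O=C(OO)c1cccc(Cl)c1
Why: Prilezhaev epoxidation is chemoselective for the electron-rich 1,1-disubstituted alkene over the conjugated enoate; the new oxirane centre is racemic and is erased in step 9.

Step 3
Reactants: 6 isoprene; 7 benzenesulfonyl chloride
Product: 8 {[(2E)-4-chloro-2-methylbut-2-en-1-yl]sulfonyl}benzene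
Conditions: CuCl (5 mol %), Et3N·HCl (5 mol %), MeCN, 100 °C, sealed tube
Reagents that add atoms: none
Why: Copper-catalysed Kharasch-type atom-transfer radical addition; the sulfonyl radical adds to the CH2 next to the methyl-bearing carbon (most stabilised allyl radical) and chlorine is delivered to the far terminus, giving the (E) 1,4-adduct.

Step 4
Reactants: 9 but-1-en-3-yne; 8 {[(2E)-4-chloro-2-methylbut-2-en-1-yl]sulfonyl}benzene
Product: 11 {[(2E,5E)-2,6-dimethylocta-2,5,7-trien-1-yl]sulfonyl}benzene, via alkenylalane 10 (not isolated)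
Conditions: Me3Al (2 equiv), Cp2ZrCl2 (0.25 equiv), ClCH2CH2Cl, rt; then 8, Pd(PPh3)4 (3 mol %), THF, rt
Reagents that add atoms: trimethylaluminium, C[Al](C)C
Why: Negishi zirconium-catalysed syn-methylalumination of the terminal alkyne fixes the (E) trisubstituted diene, and zerovalent-palladium-catalysed coupling of the alkenylalane at the unhindered CH2 terminus of the allylic chloride keeps both alkene geometries (Negishi 1,4-diene synthesis).

Step 5
Reactants: 11 {[(2E,5E)-2,6-dimethylocta-2,5,7-trien-1-yl]sulfonyl}benzene; 5 methyl (2E)-3-methyl-6-(2-methyloxiran-2-yl)hex-2-enoate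
Product: 13 (4E,8E,11E)-7-(benzenesulfonyl)-4,8,12-trimethyl-1-(2-methyloxiran-2-yl)tetradeca-4,8,11,13-tetraen-6-one, via lithiated sulfone 12 (not isolated)
Conditions: 11 (2.0 equiv), n-BuLi (2.0 equiv), THF, −78 °C; then 5, −78 to −30 °C; AcOH quench (excess 11 recovered)
Reagents that add atoms: none
Why: Claisen-type C-acylation of the α-lithio allylic sulfone, which reacts at its α carbon; the acidic β-keto sulfone is held as its enolate so no over-addition occurs, the oxirane is inert at low temperature, and the new C7 centre is removed in step 6.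

Step 6
Reactants: 13 (4E,8E,11E)-7-(benzenesulfonyl)-4,8,12-trimethyl-1-(2-methyloxiran-2-yl)tetradeca-4,8,11,13-tetraen-6-one
Product: 14 (4E,8E,11E)-4,8,12-trimethyl-1-(2-methyloxiran-2-yl)tetradeca-4,8,11,13-tetraen-6-one
Conditions: SmI2 (2.5 equiv), THF/MeOH, −78 °C
Reagents that add atoms: none
Why: Reductive desulfonylation of a β-keto sulfone by single-electron transfer (ketyl, C–S cleavage, samarium enolate) with kinetic α-protonation by methanol at −78 °C gives the β,γ-unsaturated ketone without moving the (8E) alkene into conjugation.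

Step 7
Reactants: 14 (4E,8E,11E)-4,8,12-trimethyl-1-(2-methyloxiran-2-yl)tetradeca-4,8,11,13-tetraen-6-one
Product: 15 (4E,6R,8E,11E)-4,8,12-trimethyl-1-(2-methyloxiran-2-yl)tetradeca-4,8,11,13-tetraen-6-ol
Conditions: (S)-Me-CBS oxazaborolidine (0.3 equiv), catecholborane (1.8 equiv), toluene, −78 °C; aq NaOH work-up
Reagents that add atoms: none
Why: Corey–Bakshi–Shibata reduction; the ketone binds the oxazaborolidine anti to the larger alkenyl substituent and hydride is delivered 1,2 to one face, setting (6R), while catecholborane at −78 °C leaves the oxirane and alkenes alone.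

Step 8
Reactants: 15 (4E,6R,8E,11E)-4,8,12-trimethyl-1-(2-methyloxiran-2-yl)tetradeca-4,8,11,13-tetraen-6-ol
Product: 16 (4E,6R,8E,11E)-4,8,12-trimethyl-1-(2-methyloxiran-2-yl)tetradeca-4,8,11,13-tetraen-6-yl acetate
Conditions: Ac2O, pyridine, DMAP (cat.), CH2Cl2, 0 °C to rt
Reagents that add atoms: acetic anhydride, CC(=O)OC(C)=O
Why: DMAP-catalysed O-acylation; no bond to C6 is broken, so (6R) is retained.

Step 9
Reactants: 16 (4E,6R,8E,11E)-4,8,12-trimethyl-1-(2-methyloxiran-2-yl)tetradeca-4,8,11,13-tetraen-6-yl acetate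
Product: 18 (1R,4R,4aS,8S,8aS)-8-(hydroxymethyl)-4a,8-dimethyl-3-methylidene-4-[(2E)-3-methylpenta-2,4-dien-1-yl]decahydronaphthalen-1-yl acetate, via titanium alkoxide 17 (not isolated)
Conditions: Cp2TiCl2 (2.5 equiv), Mn dust (8 equiv), THF (0.01 M), rt, slow addition of 16; dilute aq HCl work-up
Reagents that add atoms: none
Why: Proposed new method: Cp2TiCl (trivalent titanium, Nugent–RajanBabu reagent) opens the 2,2-disubstituted oxirane homolytically to a tertiary β-titanoxy radical that closes ring A (6-endo on the trisubstituted alkene) and then ring B (6-endo) through a chair–chair array; the C6 hydrogen must eclipse the alkene to avoid A(1,3) strain with the cis methyl, so the acetoxy group sits pseudo-equatorial, the radical attacks C5 anti to the C7 chain, and this with the two (E) alkenes fixes C5, C10 and C9 (trans-decalin, equatorial side chain); the bulky CH2OTiCp2Cl arm is expected to take the pseudo-equatorial site at C4, and the last tertiary radical is trapped by a second Cp2TiCl and loses a β-hydrogen from the methyl group to give the exocyclic alkene; the closest known reaction type is the titanocene-mediated radical cyclisation of 2,3-epoxypolyprenes, extended here to an oxirane that leaves no C3 oxygen and to control by a single allylic acetoxy stereocentre.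

Step 10
Reactants: 18 (1R,4R,4aS,8S,8aS)-8-(hydroxymethyl)-4a,8-dimethyl-3-methylidene-4-[(2E)-3-methylpenta-2,4-dien-1-yl]decahydronaphthalen-1-yl acetate
Product: 20 (1S,4aS,5R,8R,8aS)-8-(acetyloxy)-1,4a-dimethyl-6-methylidene-5-[(2E)-3-methylpenta-2,4-dien-1-yl]decahydronaphthalene-1-carboxylic acid, via aldehyde 19 (not isolated)
Conditions: TEMPO (0.2 equiv), PhI(OAc)2 (1.2 equiv), CH2Cl2, rt; then t-BuOH/H2O, 2-methyl-2-butene, NaClO2, NaH2PO4, 0 °C to rt
Reagents that add atoms: sodium chlorite, [Na+].[O-]Cl=O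
Why: TEMPO/PhI(OAc)2 oxidation of the neopentyl primary alcohol to the aldehyde, then Pinnick oxidation in the same flask with 2-methyl-2-butene as hypochlorite scavenger, gives the acid without touching the diene, the exocyclic alkene or the quaternary C4 centre.

Step 11
Reactants: 20 (1S,4aS,5R,8R,8aS)-8-(acetyloxy)-1,4a-dimethyl-6-methylidene-5-[(2E)-3-methylpenta-2,4-dien-1-yl]decahydronaphthalene-1-carboxylic acid
Product: 21 methyl (1S,4aS,5R,8R,8aS)-8-(acetyloxy)-1,4a-dimethyl-6-methylidene-5-[(2E)-3-methylpenta-2,4-dien-1-yl]decahydronaphthalene-1-carboxylate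
Conditions: MeI, K2CO3, DMF, rt
Reagents that add atoms: iodomethane, CI
Why: SN2 O-alkylation of the potassium carboxylate; the mild base leaves the acetate and every stereocentre untouched.

## Compound list

1 | 5-bromo-2-methylpent-1-ene | C=C(C)CCCBr | starting material
2 | methyl but-2-ynoate | CC#CC(=O)OC | starting material
3 | (4-methylpent-4-en-1-yl)magnesium bromide | C=C(C)CCC[Mg]Br | intermediate (not isolated)
4 | methyl (2E)-3,7-dimethylocta-2,7-dienoate | C=C(C)CCC/C(C)=C/C(=O)OC | intermediate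
5 | methyl (2E)-3-methyl-6-(2-methyloxiran-2-yl)hex-2-enoate (racemic oxirane) | CC1(CCC/C(C)=C/C(=O)OC)CO1 | intermediate
6 | isoprene (2-methylbuta-1,3-diene) | C=CC(C)=C | starting material
7 | benzenesulfonyl chloride | O=S(=O)(Cl)c1ccccc1 | starting material
8 | {[(2E)-4-chloro-2-methylbut-2-en-1-yl]sulfonyl}benzene | ClC/C=C(C)/CS(=O)(=O)c1ccccc1 | intermediate
9 | but-1-en-3-yne (bought as a solution) | C=CC#C | starting material
10 | dimethyl[(1E)-2-methylbuta-1,3-dien-1-yl]alumane | C[Al](C)/C=C(\C)C=C | intermediate (not isolated)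
11 | {[(2E,5E)-2,6-dimethylocta-2,5,7-trien-1-yl]sulfonyl}benzene | C=C/C(C)=C/C/C=C(C)/CS(=O)(=O)c1ccccc1 | intermediate
12 | {[(2E,5E)-1-lithio-2,6-dimethylocta-2,5,7-trien-1-yl]sulfonyl}benzene | C=C/C(C)=C/C/C=C(C)/C([Li])S(=O)(=O)c1ccccc1 | intermediate (not isolated)
13 | (4E,8E,11E)-7-(benzenesulfonyl)-4,8,12-trimethyl-1-(2-methyloxiran-2-yl)tetradeca-4,8,11,13-tetraen-6-one (diastereomer mixture at C7 and oxirane) | CC1(CCC/C(C)=C/C(=O)C(/C(C)=C/C/C=C(\C)C=C)S(=O)(=O)c2ccccc2)CO1 | intermediate
14 | (4E,8E,11E)-4,8,12-trimethyl-1-(2-methyloxiran-2-yl)tetradeca-4,8,11,13-tetraen-6-one (racemic oxirane) | CC1(CCC/C(C)=C/C(=O)C/C(C)=C/C/C=C(\C)C=C)CO1 | intermediate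
15 | (4E,6R,8E,11E)-4,8,12-trimethyl-1-(2-methyloxiran-2-yl)tetradeca-4,8,11,13-tetraen-6-ol (oxirane epimers) | CC1(CCC/C(C)=C/[C@H](O)C/C(C)=C/C/C=C(\C)C=C)CO1 | intermediate
16 | (4E,6R,8E,11E)-4,8,12-trimethyl-1-(2-methyloxiran-2-yl)tetradeca-4,8,11,13-tetraen-6-yl acetate (oxirane epimers) | CC1(CCC/C(C)=C/[C@H](OC(C)=O)C/C(C)=C/C/C=C(\C)C=C)CO1 | intermediate
17 | chlorobis(cyclopentadienyl)titanium alkoxide of 18 (tetravalent titanium) | C=C/C(C)=C/C[C@@H]1C(=C)C[C@@H](OC(C)=O)[C@H]2[C@@]1(C)CCC[C@]2(C)C[O-].[Cl-].[Ti+4].c1cc[cH-]c1.c1cc[cH-]c1 | intermediate (not isolated)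
18 | (1R,4R,4aS,8S,8aS)-8-(hydroxymethyl)-4a,8-dimethyl-3-methylidene-4-[(2E)-3-methylpenta-2,4-dien-1-yl]decahydronaphthalen-1-yl acetate | C=C/C(C)=C/C[C@@H]1C(=C)C[C@@H](OC(C)=O)[C@H]2[C@@]1(C)CCC[C@]2(C)CO | intermediate
19 | (1R,4R,4aS,8S,8aS)-8-formyl-4a,8-dimethyl-3-methylidene-4-[(2E)-3-methylpenta-2,4-dien-1-yl]decahydronaphthalen-1-yl acetate | C=C/C(C)=C/C[C@@H]1C(=C)C[C@@H](OC(C)=O)[C@H]2[C@@]1(C)CCC[C@]2(C)C=O | intermediate (not isolated)
20 | (1S,4aS,5R,8R,8aS)-8-(acetyloxy)-1,4a-dimethyl-6-methylidene-5-[(2E)-3-methylpenta-2,4-dien-1-yl]decahydronaphthalene-1-carboxylic acid | C=C/C(C)=C/C[C@@H]1C(=C)C[C@@H](OC(C)=O)[C@H]2[C@@]1(C)CCC[C@]2(C)C(=O)O | intermediate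
21 | methyl (1S,4aS,5R,8R,8aS)-8-(acetyloxy)-1,4a-dimethyl-6-methylidene-5-[(2E)-3-methylpenta-2,4-dien-1-yl]decahydronaphthalene-1-carboxylate | C=C/C(C)=C/C[C@@H]1C(=C)C[C@@H](OC(C)=O)[C@H]2[C@@]1(C)CCC[C@]2(C)C(=O)OC | target

## Step count and risks

Total step count: 11. Longest linear sequence: 9 (steps 1, 2, 5–11; the branch through steps 3 and 4 is equally long).

The three steps most likely to fail:

**Step 9 (radical bicyclisation).** This is the step without direct precedent. The doubts are the yield of a cascade run with a conjugated diene in the substrate, the face selectivity relayed from C6, and the C4 selectivity, which rests only on the size of the titanoxymethyl arm. C4 or C6 epimers and endocyclic alkene isomers would have to be removed at 18.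

The fallback cyclises before the diene exists and builds the diene on the bicycle; it sets out from 8 and comes back at 18. It removes the diene problem but not the C4 or face-selectivity risk. Copper-catalysed SN2 coupling of 8 with prop-1-ynylmagnesium bromide (CuI cat., THF, −20 °C) gives {[(2E)-2-methylhept-2-en-5-yn-1-yl]sulfonyl}benzene F1. Lithiation and acylation with 5 as in step 5 give (4E,8E)-7-(benzenesulfonyl)-4,8-dimethyl-1-(2-methyloxiran-2-yl)trideca-4,8-dien-11-yn-6-one F2. SmI2 desulfonylation gives (4E,8E)-4,8-dimethyl-1-(2-methyloxiran-2-yl)trideca-4,8-dien-11-yn-6-one F3, CBS reduction gives (4E,6R,8E)-4,8-dimethyl-1-(2-methyloxiran-2-yl)trideca-4,8-dien-11-yn-6-ol F4, and acetylation gives (4E,6R,8E)-4,8-dimethyl-1-(2-methyloxiran-2-yl)trideca-4,8-dien-11-yn-6-yl acetate F5. The Cp2TiCl cascade on this diene-free substrate gives (1R,4R,4aS,8S,8aS)-4-(but-2-yn-1-yl)-8-(hydroxymethyl)-4a,8-dimethyl-3-methylidenedecahydronaphthalen-1-yl acetate F6. Syn-hydrozirconation with Cp2Zr(H)Cl (zirconium on the methyl-bearing alkyne carbon) and Negishi coupling with vinyl bromide (ZnCl2, Pd(PPh3)4) then build the (E)-diene and give 18.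

**Step 5 (acylation of the lithiated sulfone).** The β,β-disubstituted enoate is a poor electrophile and can be deprotonated at its γ positions instead.

The fallback replaces ester acylation by aldehyde addition and oxidation; it sets out from 5 and comes back at 13. i-Bu2AlH (CH2Cl2, −78 °C) reduces 5 to (2E)-3-methyl-6-(2-methyloxiran-2-yl)hex-2-en-1-ol F7, and MnO2 gives (2E)-3-methyl-6-(2-methyloxiran-2-yl)hex-2-enal F8. Addition of lithiated sulfone 12 (THF, −78 °C) gives (4E,8E,11E)-7-(benzenesulfonyl)-4,8,12-trimethyl-1-(2-methyloxiran-2-yl)tetradeca-4,8,11,13-tetraen-6-ol F9, and Dess–Martin periodinane oxidises it to 13.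

**Step 7 (CBS reduction).** The two ketone substituents (a trisubstituted alkenyl group and an allylic CH2) differ less than in standard CBS substrates, so the ee may be insufficient for a centre that controls all others.

The fallback replaces asymmetric reduction by resolution with recycling; it sets out from 14 and comes back at 15. Luche reduction (NaBH4, CeCl3·7H2O, MeOH, −78 °C) gives racemic (4E,8E,11E)-4,8,12-trimethyl-1-(2-methyloxiran-2-yl)tetradeca-4,8,11,13-tetraen-6-ol F10. Oxidative kinetic resolution by transfer dehydrogenation with the preformed amido complex Ru[(S,S)-Tsdpen](p-cymene) in acetone at rt returns the (6S) enantiomer to ketone 14, which is recycled, and leaves (6R)-alcohol 15.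

## Further compounds

F1 | step 9 | {[(2E)-2-methylhept-2-en-5-yn-1-yl]sulfonyl}benzene | CC#CC/C=C(C)/CS(=O)(=O)c1ccccc1
F2 | step 9 | (4E,8E)-7-(benzenesulfonyl)-4,8-dimethyl-1-(2-methyloxiran-2-yl)trideca-4,8-dien-11-yn-6-one | CC1(CCC/C(C)=C/C(=O)C(/C(C)=C/CC#CC)S(=O)(=O)c2ccccc2)CO1
F3 | step 9 | (4E,8E)-4,8-dimethyl-1-(2-methyloxiran-2-yl)trideca-4,8-dien-11-yn-6-one | CC1(CCC/C(C)=C/C(=O)C/C(C)=C/CC#CC)CO1
F4 | step 9 | (4E,6R,8E)-4,8-dimethyl-1-(2-methyloxiran-2-yl)trideca-4,8-dien-11-yn-6-ol | CC1(CCC/C(C)=C/[C@H](O)C/C(C)=C/CC#CC)CO1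
F5 | step 9 | (4E,6R,8E)-4,8-dimethyl-1-(2-methyloxiran-2-yl)trideca-4,8-dien-11-yn-6-yl acetate | CC1(CCC/C(C)=C/[C@H](OC(C)=O)C/C(C)=C/CC#CC)CO1
F6 | step 9 | (1R,4R,4aS,8S,8aS)-4-(but-2-yn-1-yl)-8-(hydroxymethyl)-4a,8-dimethyl-3-methylidenedecahydronaphthalen-1-yl acetate | CC#CC[C@@H]1C(=C)C[C@@H](OC(C)=O)[C@H]2[C@@]1(C)CCC[C@]2(C)CO
F7 | step 5 | (2E)-3-methyl-6-(2-methyloxiran-2-yl)hex-2-en-1-ol | CC1(CCC/C(C)=C/CO)CO1
F8 | step 5 | (2E)-3-methyl-6-(2-methyloxiran-2-yl)hex-2-enal | CC1(CCC/C(C)=C/C=O)CO1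
F9 | step 5 | (4E,8E,11E)-7-(benzenesulfonyl)-4,8,12-trimethyl-1-(2-methyloxiran-2-yl)tetradeca-4,8,11,13-tetraen-6-ol | CC1(CCC/C(C)=C/C(O)C(/C(C)=C/C/C=C(\C)C=C)S(=O)(=O)c2ccccc2)CO1
F10 | step 7 | racemic (4E,8E,11E)-4,8,12-trimethyl-1-(2-methyloxiran-2-yl)tetradeca-4,8,11,13-tetraen-6-ol | CC1(CCC/C(C)=C/C(O)C/C(C)=C/C/C=C(\C)C=C)CO1
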